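**Plan**
- Retrosynthesis: the three MOM groups come off first. Then O1–C2 of ring C is cut (cyclodehydration), then C2–C3 and C2–C1' together, and last the C4–C4a aryl–acyl bond and the O-prenyl bond.
- Enabling feature: C2 of pyranone ring C is an sp2 carbon at the ketone oxidation level, and its only neighbours are C3, C1' of ring B and O1. It can therefore enter as carbon monoxide between a ring B aryl iodide and the C3 enolate of a ring A ketone that already carries the C3 oxygen.
- Forward, ring A is bought as 2-methoxyresorcinol. It gains its fourth oxygen by C–H borylation/oxidation and the C4–C3 unit by directed lithiation and Weinreb acylation. Ring B is bought as 4-iodophenol and prenylated.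
- The three components are joined in step 9 to the open-chain 1,3-diketone. Ring C is the only ring formed. It closes in step 10 through the single free phenol (future O1) while the C5 oxygen stays masked, which fixes the 6-methoxy rather than the 8-methoxy pattern.
- Stereochemistry: the target is achiral. The one stereocentre met on the way (C3 of the diketone) is racemic and is erased when ring C becomes aromatic. The prenyl alkene has no geometry.

Key step: step 9

Remark: flavone numbering is used for atoms throughout. The 1,3-diketone is drawn in its diketo form, and its enol and ring-chain tautomers are assumed to converge in the cyclodehydration.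

**Step 1**
Reactants: 1 2-methoxyresorcinol (2-methoxybenzene-1,3-diol)
Product: 2 2-methoxy-1,3-bis(methoxymethoxy)benzene
Conditions: MOMCl (2.5 equiv), iPr2NEt (3 equiv), CH2Cl2, 0 °C to rt
Reagents that add atoms: chloromethyl methyl ether (MOMCl), COCCl
Why: Double O-alkylation of the phenols with the very reactive chloromethyl ether under amine base (Williamson-type acetal protection) should be clean, and the MOM groups withstand every basic, reductive and organometallic step that follows while later directing the lithiation.

**Step 2**
Reactants: 2 2-methoxy-1,3-bis(methoxymethoxy)benzene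
Product: 4 4-methoxy-3,5-bis(methoxymethoxy)phenol, via aryl pinacol boronate 3 (not isolated)
Conditions: [Ir(OMe)(cod)]2 (1.5 mol%), dtbpy (3 mol%), B2pin2 (1.0 equiv), THF, 80 °C (sealed); then 30% aq H2O2, aq NaOH, THF, 0 °C; aq NH4Cl
Reagents that add atoms: bis(pinacolato)diboron, CC1(C)OB(OC1(C)C)B1OC(C)(C)C(C)(C)O1 (boryl group of 3 only); hydrogen peroxide, OO (phenol oxygen of 4)
Why: Iridium-catalysed aromatic C–H borylation is governed by sterics and should touch only C5, the one ring C–H of this 1,2,3-trisubstituted benzene without an ortho neighbour, after which basic peroxide oxidises the C–B bond in place (1,2-aryl shift from boron to oxygen) without harm to the MOM acetals.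

**Step 3**
Reactants: 4 4-methoxy-3,5-bis(methoxymethoxy)phenol
Product: 5 5-(benzyloxy)-2-methoxy-1,3-bis(methoxymethoxy)benzene
Conditions: BnBr (1.1 equiv), K2CO3, DMF, rt
Reagents that add atoms: benzyl bromide, BrCc1ccccc1
Why: Williamson ether synthesis on the only free hydroxyl marks the future O1 with a group that is orthogonal to MOM, tolerates n-BuLi and can be removed by hydrogenolysis while the molecule still holds no alkene.

**Step 4**
Reactants: 6 methyl glycolate
Product: 7 methyl 2-(methoxymethoxy)acetate
Conditions: MOMCl (1.3 equiv), iPr2NEt (1.5 equiv), CH2Cl2, 0 °C to rt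
Reagents that add atoms: chloromethyl methyl ether (MOMCl), COCCl
Why: MOM acetal formation on the primary alcohol with a hindered amine base avoids alkoxide-driven self-condensation of the hydroxy ester and puts the future C3 oxygen in place under the same protecting group as the ring oxygens.

**Step 5**
Reactants: 7 methyl 2-(methoxymethoxy)acetate
Product: 8 N-methoxy-2-(methoxymethoxy)-N-methylacetamide
Conditions: MeNH(OMe)·HCl (1.5 equiv), iPrMgCl (3.0 equiv), THF, −20 to 0 °C
Reagents that add atoms: N,O-dimethylhydroxylamine hydrochloride, CNOC.Cl
Why: The chloromagnesium amide made in the flask from the amine salt and iPrMgCl attacks the methyl ester directly (Weinreb amide synthesis by ester aminolysis), and the cold, short reaction leaves the acetal and the alpha-protons alone.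

**Step 6**
Reactants: 5 5-(benzyloxy)-2-methoxy-1,3-bis(methoxymethoxy)benzene; 8 N-methoxy-2-(methoxymethoxy)-N-methylacetamide
Product: 10 1-[2-(benzyloxy)-5-methoxy-4,6-bis(methoxymethoxy)phenyl]-2-(methoxymethoxy)ethan-1-one, via aryllithium 9 (not isolated)
Conditions: n-BuLi (1.1 equiv), THF, −10 to 0 °C; then 8 (1.2 equiv), −78 to 0 °C; aq NH4Cl
Reagents that add atoms: n-butyllithium, [Li]CCCC (lithium of 9 only)
Why: Directed ortho-metalation is regiochemically unambiguous because the two remaining ring C–H bonds are equivalent by symmetry and each sits between the cooperating OMOM and OBn donors, and the Weinreb ketone synthesis then forms C4–C4a and stops at the ketone through N-methoxy chelation until the quench.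

**Step 7**
Reactants: 10 1-[2-(benzyloxy)-5-methoxy-4,6-bis(methoxymethoxy)phenyl]-2-(methoxymethoxy)ethan-1-one
Product: 11 1-[2-hydroxy-5-methoxy-4,6-bis(methoxymethoxy)phenyl]-2-(methoxymethoxy)ethan-1-one
Conditions: H2 (1 atm), 10% Pd/C, EtOAc, rt
Reagents that add atoms: none
Why: Catalytic hydrogenolysis cleaves the benzylic C–O bond selectively, since MOM acetals are inert and the twisted, electron-rich, di-ortho-substituted aryl ketone is reduced only slowly at one atmosphere, and it frees exactly the phenol that is to become O1.

**Step 8**
Reactants: 12 4-iodophenol; 13 prenyl bromide (1-bromo-3-methylbut-2-ene)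
Product: 14 1-iodo-4-[(3-methylbut-2-en-1-yl)oxy]benzene (1-iodo-4-prenyloxybenzene)
Conditions: K2CO3, acetone, reflux
Reagents that add atoms: none
Why: Williamson ether synthesis with a carbonate base should give SN2 attack of the phenoxide oxygen at the primary allylic carbon of 13 and leaves the aryl iodide untouched.

**Step 9**
Reactants: 11 1-[2-hydroxy-5-methoxy-4,6-bis(methoxymethoxy)phenyl]-2-(methoxymethoxy)ethan-1-one; 14 1-iodo-4-prenyloxybenzene; 15 carbon monoxide
Product: 17 racemic 1-[2-hydroxy-5-methoxy-4,6-bis(methoxymethoxy)phenyl]-2-(methoxymethoxy)-3-[4-(prenyloxy)phenyl]propane-1,3-dione, via disodium phenoxide enolate 16 (not isolated)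
Conditions: 11, NaN(SiMe3)2 (3.2 equiv), THF, 0 °C; then 14 (1.3 equiv), Pd(dba)2 (5 mol%), dppp (6 mol%), CO (1 atm), THF–dioxane, 70 °C; aq NH4Cl
Reagents that add atoms: sodium bis(trimethylsilyl)amide, C[Si](C)(C)[N-][Si](C)(C)C.[Na+] (sodium of 16 only)
Why: Oxidative addition of the carbon–iodine bond of 14 to zerovalent palladium and migratory insertion of CO (fast for the electron-rich 4-alkoxyaryl group) forge C2–C1' in an aroyl-palladium iodide; the enolate carbon of 16 then replaces iodide on the metal and reductive elimination forges C2–C3 and returns zerovalent palladium. The closest known reaction type is the palladium-catalysed carbonylative alpha-arylation of aryl alkyl ketones with aryl iodides to 1,3-diketones, which has also been run on 2-hydroxyaryl ketones on the way to flavones. No ring closes here, and the single new stereocentre (C3) arises racemic with no controlling element needed, since it is epimerisable and becomes sp2 in step 10. The selectivity required is acylation at the enolate carbon in preference to the enolate oxygen, the phenoxide or the amide base: acyl transfer within the palladium coordination sphere favours carbon, the bulky silylamide is a poor partner, and any aryl ester that arises through the phenoxide is carried by the excess base through a Baker–Venkataraman acyl shift to the same 17. The third equivalent of base holds 17 as its stabilised enolate, which blocks a second acylation and retro-Claisen cleavage. The trisubstituted prenyl ether binds zerovalent palladium far less readily than the aryl iodide adds to it, so Tsuji–Trost ionisation should not compete under CO.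

**Step 10**
Reactants: 17 racemic 1-[2-hydroxy-5-methoxy-4,6-bis(methoxymethoxy)phenyl]-2-(methoxymethoxy)-3-[4-(prenyloxy)phenyl]propane-1,3-dione
Product: 18 6-methoxy-3,5,7-tris(methoxymethoxy)-2-[4-(prenyloxy)phenyl]-4H-chromen-4-one
Conditions: NaOAc (5 equiv), AcOH, 100 °C
Reagents that add atoms: none
Why: Acid-catalysed cyclodehydration as in the last stage of a Baker–Venkataraman flavone synthesis: the only free phenol adds 6-exo-trig to the aroyl carbonyl C2 and water is lost across C2–C3, while the acetate buffer keeps the medium too weakly acidic to unmask the C5 oxygen or the prenyl ether, so that only the 6-methoxy isomer can arise.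

**Step 11**
Reactants: 18 6-methoxy-3,5,7-tris(methoxymethoxy)-2-[4-(prenyloxy)phenyl]-4H-chromen-4-one
Product: 19 3,5,7-trihydroxy-6-methoxy-2-{4-[(3-methylbut-2-en-1-yl)oxy]phenyl}-4H-chromen-4-one (3,5,7-trihydroxy-6-methoxy-4'-prenyloxyflavone)
Conditions: 2 M aq HCl, MeOH–THF, 40 °C
Reagents that add atoms: none
Why: Acid-catalysed acetal hydrolysis removes the three MOM groups through oxocarbenium ions (those on O3 and O5 helped by the neighbouring C4 carbonyl) much faster than the aryl prenyl ether can ionise in dilute aqueous methanolic acid at 40 °C, and the conditions stay far below those of a Wessely–Moser ring-opening isomerisation.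

**Compound list**
1 | 2-methoxyresorcinol | COc1c(O)cccc1O | starting material
2 | 2-methoxy-1,3-bis(methoxymethoxy)benzene | COCOc1cccc(OCOC)c1OC | intermediate
3 | 2-[4-methoxy-3,5-bis(methoxymethoxy)phenyl]-4,4,5,5-tetramethyl-1,3,2-dioxaborolane (not isolated) | COCOc1cc(B2OC(C)(C)C(C)(C)O2)cc(OCOC)c1OC | intermediate
4 | 4-methoxy-3,5-bis(methoxymethoxy)phenol | COCOc1cc(O)cc(OCOC)c1OC | intermediate
5 | 5-(benzyloxy)-2-methoxy-1,3-bis(methoxymethoxy)benzene | COCOc1cc(OCc2ccccc2)cc(OCOC)c1OC | intermediate
6 | methyl glycolate | COC(=O)CO | starting material
7 | methyl 2-(methoxymethoxy)acetate | COCOCC(=O)OC | intermediate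
8 | N-methoxy-2-(methoxymethoxy)-N-methylacetamide | COCOCC(=O)N(C)OC | intermediate
9 | [2-(benzyloxy)-5-methoxy-4,6-bis(methoxymethoxy)phenyl]lithium (not isolated) | [Li]c1c(OCc2ccccc2)cc(OCOC)c(OC)c1OCOC | intermediate
10 | 1-[2-(benzyloxy)-5-methoxy-4,6-bis(methoxymethoxy)phenyl]-2-(methoxymethoxy)ethan-1-one | COCOCC(=O)c1c(OCc2ccccc2)cc(OCOC)c(OC)c1OCOC | intermediate
11 | 1-[2-hydroxy-5-methoxy-4,6-bis(methoxymethoxy)phenyl]-2-(methoxymethoxy)ethan-1-one | COCOCC(=O)c1c(O)cc(OCOC)c(OC)c1OCOC | intermediate
12 | 4-iodophenol | Oc1ccc(I)cc1 | starting material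
13 | prenyl bromide | CC(C)=CCBr | starting material
14 | 1-iodo-4-prenyloxybenzene | CC(C)=CCOc1ccc(I)cc1 | intermediate
15 | carbon monoxide | [C-]#[O+] | starting material
16 | disodium phenoxide enolate of 11 (enolate geometry not defined, not isolated) | COCOC=C([O-])c1c([O-])cc(OCOC)c(OC)c1OCOC.[Na+].[Na+] | intermediate
17 | racemic 1-[2-hydroxy-5-methoxy-4,6-bis(methoxymethoxy)phenyl]-2-(methoxymethoxy)-3-[4-(prenyloxy)phenyl]propane-1,3-dione | COCOC(C(=O)c1ccc(OCC=C(C)C)cc1)C(=O)c1c(O)cc(OCOC)c(OC)c1OCOC | intermediate
18 | 6-methoxy-3,5,7-tris(methoxymethoxy)-2-[4-(prenyloxy)phenyl]-4H-chromen-4-one | COCOc1cc2oc(-c3ccc(OCC=C(C)C)cc3)c(OCOC)c(=O)c2c(OCOC)c1OC | intermediate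
19 | 3,5,7-trihydroxy-6-methoxy-4'-prenyloxyflavone | COc1c(O)cc2oc(-c3ccc(OCC=C(C)C)cc3)c(O)c(=O)c2c1O | target

**Total step count:** 11
**Longest linear sequence:** 8 steps (1, 2, 3, 6, 7, 9, 10, 11) from 2-methoxyresorcinol

**Steps most likely to fail**

**Step 9.** Several processes could erode this step:
- capture of the aroyl-palladium species at oxygen or nitrogen
- sluggish transfer to the hindered alpha-alkoxy enolate
- direct non-carbonylative arylation
- palladium-induced ionisation of the prenyl ether in the hot, strongly basic medium

The fallback sets out from 11, 14 and 15 and comes back at 17. It separates the two bond formations into two known operations and still takes C2 from carbon monoxide. Aryloxycarbonylation of 14 with the phenol of 11 as nucleophile (Pd(OAc)2, Xantphos, Et3N, CO 1 atm, toluene, 80 °C) should give the aryl ester 4-methoxy-3,5-bis(methoxymethoxy)-2-[(methoxymethoxy)acetyl]phenyl 4-(prenyloxy)benzoate F1, in which C2–C1' is already made. A Baker–Venkataraman rearrangement (KOtBu, THF, 0 °C) then moves the aroyl group from oxygen to the C3 enolate carbon and delivers 17.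

**Step 11.** Acid-induced ionisation of the aryl prenyl ether could lead to loss of the prenyl group or its migration to a ring carbon. This could set in while the slowest acetal, on O7, is still being cleaved. The fallback sets out from 18 and comes back at 19. It exchanges the acetals for silyl ethers without any protic acid. Me3SiOTf and 2,2'-bipyridyl in MeCN (0 °C to rt) should convert the three MOM ethers into 6-methoxy-2-[4-(prenyloxy)phenyl]-3,5,7-tris(trimethylsilyloxy)-4H-chromen-4-one F2. Water at neutral pH then hydrolyses the labile silyl ethers to 19.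

**Step 6.** Three processes could compete here:
- benzylic deprotonation followed by Wittig rearrangement
- incomplete lithiation of the very electron-rich ring
- proton transfer from the Weinreb amide to the hindered aryllithium in place of addition

The fallback sets out from 5 and comes back at 10. It replaces deprotonation by halogen–metal exchange. Electrophilic iodination (NIS, MeCN, 0 °C) of the only type of ring C–H should give 1-(benzyloxy)-2-iodo-4-methoxy-3,5-bis(methoxymethoxy)benzene F3. Iodine–magnesium exchange with iPrMgCl·LiCl (THF, −20 °C) gives the less basic [2-(benzyloxy)-5-methoxy-4,6-bis(methoxymethoxy)phenyl]magnesium chloride F4, which is acylated by 8 to give 10.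

**Further compounds**
F1 | step 9 | 4-methoxy-3,5-bis(methoxymethoxy)-2-[(methoxymethoxy)acetyl]phenyl 4-(prenyloxy)benzoate | COCOCC(=O)c1c(OC(=O)c2ccc(OCC=C(C)C)cc2)cc(OCOC)c(OC)c1OCOC
F2 | step 11 | 6-methoxy-2-[4-(prenyloxy)phenyl]-3,5,7-tris(trimethylsilyloxy)-4H-chromen-4-one | COc1c(O[Si](C)(C)C)cc2oc(-c3ccc(OCC=C(C)C)cc3)c(O[Si](C)(C)C)c(=O)c2c1O[Si](C)(C)C
F3 | step 6 | 1-(benzyloxy)-2-iodo-4-methoxy-3,5-bis(methoxymethoxy)benzene | COCOc1cc(OCc2ccccc2)c(I)c(OCOC)c1OC
F4 | step 6 | [2-(benzyloxy)-5-methoxy-4,6-bis(methoxymethoxy)phenyl]magnesium chloride | COCOc1cc(OCc2ccccc2)c([Mg]Cl)c(OCOC)c1OC
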